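**Retrosynthetic overview**
1. Target 28 comes from alcohol 27 by O-acetylation. 27 comes from aldehyde 24 and 4-bromofuran-2(5H)-one 25 by an enantioselective Ni/Cr alkenylation that brings in the intact butenolide and sets the carbinol centre (the new step).
2. 24 comes from hydroxy aldehyde 15 and phosphono-lactone 21 by a Z-selective Horner–Wadsworth–Emmons reaction. The γ-lactone ring of 21 is taken intact from (5S)-5-(hydroxymethyl)oxolan-2-one 16.
3. 15 comes from two iterative copper 1,2-metallate rearrangements of (4,5-dihydrofuran-2-yl)lithium 2 (alkyl shift from Cu to C with ring opening, then MeI). 2 is made once from 2,3-dihydrofuran 1 and serves both rounds; the chain starts from the C3 acetal bromide 3.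
4. Ring order: no ring is built de novo. Two dihydrofuran rings are opened in the 1,2-shifts, the γ-lactone is attached first (step 8) and the butenolide last (step 10).

Assumption: the target is taken as drawn, i.e. (R) at the acetoxy carbon, (S) at the lactone carbon, E,E chain alkenes and a Z-alkylidene lactone (chain cis to the lactone C=O).

**Route**

Step 1
Reactants: 1 2,3-dihydrofuran
Product: 2 (4,5-dihydrofuran-2-yl)lithium, obtained as a titrated THF/pentane stock solution
Conditions: t-BuLi (0.95 equiv), THF/pentane, −78 → 0 °C, 30 min; kept under Ar at −30 °C, titrated before each use, batch sized for steps 2 and 4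
Reagents that add atoms: tert-butyllithium, CC(C)(C)[Li]
Why: Directed α-lithiation of the cyclic enol ether (deprotonation of the vinylic C–H next to oxygen) is clean with t-BuLi in THF, and the cold solution keeps its titre long enough to feed both cuprate steps.

Step 2
Reactants: 3 2-(2-bromoethyl)-1,3-dioxolane, 2 (4,5-dihydrofuran-2-yl)lithium
Product: 8 (3E)-6-(1,3-dioxolan-2-yl)-4-methylhex-3-en-1-ol, via [2-(1,3-dioxolan-2-yl)ethyl]lithium 4 (not isolated), via [2-(1,3-dioxolan-2-yl)ethyl]copper 5 (not isolated), via lithium alkyl(dihydrofuranyl)cuprate 6 (not isolated), via ring-opened alkenylcopper alkoxide 7 (not isolated)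
Conditions: 3, t-BuLi (2.1 equiv), Et2O, −78 °C; CuBr·SMe2 (1 equiv), Me2S, −78 → −40 °C; 2 (1.05 equiv, stock solution), −78 °C → rt; MeI, rt; then H2O
Reagents that add atoms: iodomethane, CI
Why: Copper 1,2-metallate rearrangement (Kocienski type): in cuprate 6 the alkyl group shifts from copper to the oxygen-bearing alkenyl carbon with inversion and loss of the ring alkoxide, and methylation of alkenylcopper 7 with retention puts the migrated chain trans and the methyl cis to the hydroxyethyl arm, so the alkene is E.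

Step 3
Reactants: 8 (3E)-6-(1,3-dioxolan-2-yl)-4-methylhex-3-en-1-ol
Product: 9 2-[(3E)-6-iodo-3-methylhex-3-en-1-yl]-1,3-dioxolane
Conditions: PPh3, I2, imidazole, CH2Cl2, 0 °C → rt
Reagents that add atoms: iodine, II
Why: Appel-type iodination, an SN2 displacement of the oxyphosphonium by iodide at the primary carbon; the imidazole buffer keeps the dioxolane and the alkene intact.

Step 4
Reactants: 9 2-[(3E)-6-iodo-3-methylhex-3-en-1-yl]-1,3-dioxolane, 2 (4,5-dihydrofuran-2-yl)lithium
Product: 15 (4E,8E)-11-hydroxy-4,8-dimethylundeca-4,8-dienal, via homoallylic alkyllithium 10 (not isolated), via homoallylic alkylcopper 11 (not isolated), via lithium alkyl(dihydrofuranyl)cuprate 12 (not isolated), via ring-opened alkenylcopper alkoxide 13 (not isolated), via dienol acetal 14 (not isolated)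
Conditions: 9, t-BuLi (2.1 equiv), Et2O/pentane, −78 °C; CuBr·SMe2 (1 equiv), Me2S, −78 → −40 °C; 2 (1.05 equiv, stock solution), −78 °C → rt; MeI, rt; then 2 M HCl, THF, rt, 3 h
Reagents that add atoms: iodomethane, CI; water, O
Why: Second copper 1,2-metallate rearrangement after clean lithium–iodine exchange: the same 1,2-alkyl shift with inversion and retentive methylation gives the second E-alkene, and the acidic work-up hydrolyses the dioxolane (acetal hydrolysis) to the aldehyde, which cannot cyclise onto the 4,5-alkene.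

Step 5
Reactants: 16 (5S)-5-(hydroxymethyl)oxolan-2-one
Product: 17 (2S)-5-oxooxolane-2-carbaldehyde
Conditions: (COCl)2, DMSO, CH2Cl2, −78 °C; Et3N, −78 → 0 °C; used crude
Reagents that add atoms: none
Why: Swern oxidation gives the α-alkoxy aldehyde under cold, briefly basic conditions, so the (S)-centre, which comes from the chiral-pool lactone, is not epimerised.

Step 6
Reactants: 17 (2S)-5-oxooxolane-2-carbaldehyde
Product: 18 (5S)-5-(2-methylprop-1-en-1-yl)oxolan-2-one
Conditions: [i-PrPPh3]I, n-BuLi, THF, 0 °C; then 17, −78 °C → rt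
Reagents that add atoms: isopropyltriphenylphosphonium iodide, CC(C)[P+](c1ccccc1)(c1ccccc1)c1ccccc1.[I-]
Why: Wittig olefination with the non-stabilised isopropylidene ylide at −78 °C is faster than attack on the lactone or enolisation of the aldehyde, so the (S)-centre is kept, and the symmetric ylide leaves no alkene geometry to control.

Step 7
Reactants: 18 (5S)-5-(2-methylprop-1-en-1-yl)oxolan-2-one
Product: 21 diethyl [(5S)-5-(2-methylprop-1-en-1-yl)-2-oxooxolan-3-yl]phosphonate (C3 epimers), via lithium lactone enolate 19 (not isolated), via lactone phosphonite 20 (not isolated)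
Conditions: LiN(i-Pr)2, THF, −78 °C; ClP(OEt)2, −78 °C → rt; then air (O2), rt
Reagents that add atoms: diethyl chlorophosphite, CCOP(Cl)OCC; dioxygen, O=O
Why: Enolate C-phosphinylation with the trivalent phosphorus chloride followed by air oxidation (Wiemer-type phosphonate synthesis) places the phosphonate on the α-carbon; the new α-centre is an epimer mixture that becomes sp2 in step 8, and the γ-centre is not touched.

Step 8
Reactants: 15 (4E,8E)-11-hydroxy-4,8-dimethylundeca-4,8-dienal, 21 diethyl [(5S)-5-(2-methylprop-1-en-1-yl)-2-oxooxolan-3-yl]phosphonate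
Product: 23 (3Z,5S)-3-[(4E,8E)-11-hydroxy-4,8-dimethylundeca-4,8-dien-1-ylidene]-5-(2-methylprop-1-en-1-yl)oxolan-2-one, via potassium phosphonate carbanion 22 (not isolated)
Conditions: 21 (1.3 equiv), KN(SiMe3)2 (1.25 equiv), 18-crown-6 (3 equiv), THF, −78 °C; then 15, −78 °C, 3 h; aq NH4Cl at −78 °C; chromatography to remove the minor E-isomer
Reagents that add atoms: none
Why: Horner–Wadsworth–Emmons olefination under Still–Gennari-type kinetic conditions (dissociated potassium phosphonate, −78 °C), where fast irreversible collapse of the first adduct favours the Z-alkylidene lactone (chain cis to C=O); the stabilised anion does not deprotonate the remote hydroxyl.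

Step 9
Reactants: 23 (3Z,5S)-3-[(4E,8E)-11-hydroxy-4,8-dimethylundeca-4,8-dien-1-ylidene]-5-(2-methylprop-1-en-1-yl)oxolan-2-one
Product: 24 (3Z,5S)-3-[(4E,8E)-4,8-dimethyl-11-oxoundeca-4,8-dien-1-ylidene]-5-(2-methylprop-1-en-1-yl)oxolan-2-one
Conditions: Dess–Martin periodinane, NaHCO3, CH2Cl2, 0 °C; used crude at once
Reagents that add atoms: none
Why: Dess–Martin oxidation under buffered, non-basic conditions gives the β,γ-unsaturated aldehyde without moving the E-alkene into conjugation and without touching the Z-alkylidene lactone.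

Step 10
Reactants: 24 (3Z,5S)-3-[(4E,8E)-4,8-dimethyl-11-oxoundeca-4,8-dien-1-ylidene]-5-(2-methylprop-1-en-1-yl)oxolan-2-one, 25 4-bromofuran-2(5H)-one
Product: 27 (3Z,5S)-3-[(4E,8E,11R)-11-hydroxy-4,8-dimethyl-11-(5-oxo-2,5-dihydrofuran-3-yl)undeca-4,8-dien-1-ylidene]-5-(2-methylprop-1-en-1-yl)oxolan-2-one, via trimethylsilyl ether 26 (not isolated)
Conditions: CrCl2 (10 mol %), chiral sulfonamide–oxazoline ligand L* (Kishi type, N-[2-(4-isopropyl-4,5-dihydro-1,3-oxazol-2-yl)-6-methylphenyl]methanesulfonamide, antipode chosen for Si-face addition, 11 mol %), Et3N (20 mol %), NiCl2(2,9-dimethyl-1,10-phenanthroline) (2 mol %), Mn powder (2 equiv), Me3SiCl (1.5 equiv), LiCl, MeCN, rt; then 1 M HCl, THF, 0 °C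
Reagents that add atoms: none
Why: Proposed new method: a catalytic asymmetric Nozaki–Hiyama–Kishi coupling with a 4-halobutenolide as the halide partner, in which zerovalent nickel inserts into the activated C4–Br bond of 25 (a β-bromo enoate), the alkenyl group passes to trivalent chromium bound to the chiral sulfonamide–oxazoline ligand, and this weakly basic, strictly 1,2-selective alkenylchromium adds to the Si face of the aldehyde to give the (R)-carbinol as silyl ether 26 (Me3SiCl frees the chromium alkoxide and Mn returns chromium to the divalent state), while both lactones, the enolisable β,γ-unsaturated aldehyde and the acidic butenolide CH2 are left alone; the closest known reactions are catalytic asymmetric Ni/Cr couplings of β-iodoacrylates and simple alkenyl iodides with aliphatic aldehydes.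

Step 11
Reactants: 27 (3Z,5S)-3-[(4E,8E,11R)-11-hydroxy-4,8-dimethyl-11-(5-oxo-2,5-dihydrofuran-3-yl)undeca-4,8-dien-1-ylidene]-5-(2-methylprop-1-en-1-yl)oxolan-2-one
Product: 28 (1R,3E,7E)-4,8-dimethyl-11-[(3Z,5S)-5-(2-methylprop-1-en-1-yl)-2-oxooxolan-3-ylidene]-1-(5-oxo-2,5-dihydrofuran-3-yl)undeca-3,7-dien-1-yl acetate (CNP0310925.2)
Conditions: Ac2O, pyridine, CH2Cl2, 0 °C → rt
Reagents that add atoms: acetic anhydride, CC(=O)OC(C)=O
Why: Pyridine-mediated O-acetylation (nucleophilic acyl substitution at the anhydride) does not break the C–O bond, so the (R)-configuration is retained, and leaving out stronger nucleophilic catalysts protects the Z-alkylidene lactone from addition–elimination isomerisation.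

**Compound list**
1 | 2,3-dihydrofuran | C1CC=CO1 | starting material
2 | (4,5-dihydrofuran-2-yl)lithium | [Li]C1=CCCO1 | intermediate
3 | 2-(2-bromoethyl)-1,3-dioxolane | BrCCC1OCCO1 | starting material
4 | [2-(1,3-dioxolan-2-yl)ethyl]lithium | [Li]CCC1OCCO1 | intermediate
5 | [2-(1,3-dioxolan-2-yl)ethyl]copper | [Cu]CCC1OCCO1 | intermediate
6 | lithium [2-(1,3-dioxolan-2-yl)ethyl](4,5-dihydrofuran-2-yl)cuprate | [Li+].C1COC(CC[Cu-]C2=CCCO2)O1 | intermediate
7 | lithium (3Z)-4-cuprio-6-(1,3-dioxolan-2-yl)hex-3-en-1-olate (Cu cis to the oxidoethyl arm) | [Li+].[O-]CC/C=C(\[Cu])CCC1OCCO1 | intermediate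
8 | (3E)-6-(1,3-dioxolan-2-yl)-4-methylhex-3-en-1-ol | OCC/C=C(\C)CCC1OCCO1 | intermediate
9 | 2-[(3E)-6-iodo-3-methylhex-3-en-1-yl]-1,3-dioxolane | ICC/C=C(\C)CCC1OCCO1 | intermediate
10 | [(3E)-6-(1,3-dioxolan-2-yl)-4-methylhex-3-en-1-yl]lithium | [Li]CC/C=C(\C)CCC1OCCO1 | intermediate
11 | [(3E)-6-(1,3-dioxolan-2-yl)-4-methylhex-3-en-1-yl]copper | [Cu]CC/C=C(\C)CCC1OCCO1 | intermediate
12 | lithium (4,5-dihydrofuran-2-yl)[(3E)-6-(1,3-dioxolan-2-yl)-4-methylhex-3-en-1-yl]cuprate | [Li+].O1CCC=C1[Cu-]CC/C=C(\C)CCC1OCCO1 | intermediate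
13 | lithium (3Z,7E)-4-cuprio-10-(1,3-dioxolan-2-yl)-8-methyldeca-3,7-dien-1-olate | [Li+].[O-]CC/C=C(\[Cu])CC/C=C(\C)CCC1OCCO1 | intermediate
14 | (3E,7E)-10-(1,3-dioxolan-2-yl)-4,8-dimethyldeca-3,7-dien-1-ol | OCC/C=C(\C)CC/C=C(\C)CCC1OCCO1 | intermediate
15 | (4E,8E)-11-hydroxy-4,8-dimethylundeca-4,8-dienal | OCC/C=C(\C)CC/C=C(\C)CCC=O | intermediate
16 | (5S)-5-(hydroxymethyl)oxolan-2-one | O=C1CC[C@@H](CO)O1 | starting material
17 | (2S)-5-oxooxolane-2-carbaldehyde | O=C1CC[C@@H](C=O)O1 | intermediate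
18 | (5S)-5-(2-methylprop-1-en-1-yl)oxolan-2-one | O=C1CC[C@@H](C=C(C)C)O1 | intermediate
19 | lithium (2S)-2-(2-methylprop-1-en-1-yl)-2,3-dihydrofuran-5-olate (enolate of 18) | [Li+].[O-]C1=CC[C@@H](C=C(C)C)O1 | intermediate
20 | diethyl [(5S)-5-(2-methylprop-1-en-1-yl)-2-oxooxolan-3-yl]phosphonite | CCOP(OCC)C1C[C@@H](C=C(C)C)OC1=O | intermediate
21 | diethyl [(5S)-5-(2-methylprop-1-en-1-yl)-2-oxooxolan-3-yl]phosphonate (C3 epimers) | CCOP(=O)(OCC)C1C[C@@H](C=C(C)C)OC1=O | intermediate
22 | potassium salt of the C3 carbanion of 21 | [K+].CCOP(=O)(OCC)[C-]1C[C@@H](C=C(C)C)OC1=O | intermediate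
23 | (3Z,5S)-3-[(4E,8E)-11-hydroxy-4,8-dimethylundeca-4,8-dien-1-ylidene]-5-(2-methylprop-1-en-1-yl)oxolan-2-one | OCC/C=C(\C)CC/C=C(\C)CC/C=C1/C[C@@H](C=C(C)C)OC1=O | intermediate
24 | (3Z,5S)-3-[(4E,8E)-4,8-dimethyl-11-oxoundeca-4,8-dien-1-ylidene]-5-(2-methylprop-1-en-1-yl)oxolan-2-one | O=CC/C=C(\C)CC/C=C(\C)CC/C=C1/C[C@@H](C=C(C)C)OC1=O | intermediate
25 | 4-bromofuran-2(5H)-one | O=C1OCC(Br)=C1 | starting material
26 | trimethylsilyl ether of 27 | C[Si](C)(C)O[C@H](C/C=C(\C)CC/C=C(\C)CC/C=C1/C[C@@H](C=C(C)C)OC1=O)C1=CC(=O)OC1 | intermediate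
27 | (3Z,5S)-3-[(4E,8E,11R)-11-hydroxy-4,8-dimethyl-11-(5-oxo-2,5-dihydrofuran-3-yl)undeca-4,8-dien-1-ylidene]-5-(2-methylprop-1-en-1-yl)oxolan-2-one | O[C@H](C/C=C(\C)CC/C=C(\C)CC/C=C1/C[C@@H](C=C(C)C)OC1=O)C1=CC(=O)OC1 | intermediate
28 | (1R,3E,7E)-4,8-dimethyl-11-[(3Z,5S)-5-(2-methylprop-1-en-1-yl)-2-oxooxolan-3-ylidene]-1-(5-oxo-2,5-dihydrofuran-3-yl)undeca-3,7-dien-1-yl acetate | CC(=O)O[C@H](C/C=C(\C)CC/C=C(\C)CC/C=C1/C[C@@H](C=C(C)C)OC1=O)C1=CC(=O)OC1 | target

**Totals**
Total step count: 11.
Longest linear sequence: 8 steps (1, 2, 3, 4, 8, 9, 10, 11); steps 5–7 form the lactone branch.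

**Steps most likely to fail, with fallbacks**

Step 10, the proposed new Ni/Cr coupling, carries the most risk. The butenolid-4-yl metal species could lose the ring acyloxy group by β-elimination to an allenoate, bromide 25 could homocouple on nickel, and the facial selectivity is untested, so the ligand antipode and the sense of induction must be checked by Mosher ester analysis. The fallback uses only known chemistry; it sets out from aldehyde 24 and comes back at target 28. 3-Bromofuran is lithiated (n-BuLi, THF, −78 °C) to furan-3-yllithium F3, which is transmetalated with EtZnCl (with N,N,N',N'-tetraethylethylenediamine to bind the lithium chloride) to ethyl(furan-3-yl)zinc F4. F4 adds to 24 under catalysis by the amino alcohol (−)-MIB (or its antipode, chosen for Si-face attack) to give (3Z,5S)-3-[(4E,8E,11R)-11-(furan-3-yl)-11-hydroxy-4,8-dimethylundeca-4,8-dien-1-ylidene]-5-(2-methylprop-1-en-1-yl)oxolan-2-one F5. Acetylation (Ac2O, pyridine) gives (1R,3E,7E)-1-(furan-3-yl)-4,8-dimethyl-11-[(3Z,5S)-5-(2-methylprop-1-en-1-yl)-2-oxooxolan-3-ylidene]undeca-3,7-dien-1-yl acetate F6. Sensitised photo-oxygenation (O2, rose bengal, hν, i-Pr2NEt, CH2Cl2, −78 °C) converts the 3-substituted furan regioselectively into the 4-substituted 5-hydroxybutenolide (1R,3E,7E)-1-(2-hydroxy-5-oxo-2,5-dihydrofuran-3-yl)-4,8-dimethyl-11-[(3Z,5S)-5-(2-methylprop-1-en-1-yl)-2-oxooxolan-3-ylidene]undeca-3,7-dien-1-yl acetate F7. Reduction with NaBH4 (EtOH, 0 °C) and acidification reduces the masked aldehyde and relactonises to 28.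

Step 8 may give an unsatisfactory Z/E ratio, since kinetic Z-selectivity of phosphono-lactones with aliphatic aldehydes is only moderate. The fallback sets out from 15 and 21 and comes back at 23. The olefination is run under Masamune–Roush conditions (LiCl, DBU, MeCN, rt), which give mainly (3E,5S)-3-[(4E,8E)-11-hydroxy-4,8-dimethylundeca-4,8-dien-1-ylidene]-5-(2-methylprop-1-en-1-yl)oxolan-2-one F2. F2 is then isomerised photochemically (benzophenone as triplet sensitiser, 350 nm, benzene, rt) to an E/Z photostationary mixture. 23 is separated by chromatography (AgNO3-impregnated silica if needed) and recovered F2 is irradiated again.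

Step 2 depends on bromine–lithium exchange of a primary bromide and on an acetal-bearing alkylcopper surviving the warm-up needed for the 1,2-shift. The fallback sets out from 2 and 3 and comes back at 8. The lithiated dihydrofuran 2 is alkylated with bromide 3 (THF, DMPU, −30 °C → rt) to give 5-[2-(1,3-dioxolan-2-yl)ethyl]-2,3-dihydrofuran F1. The enol-ether C–O bond of F1 is then replaced by methyl with retention in a Wenkert-type coupling (MeMgBr, NiCl2(PPh3)2 cat., toluene, 80 °C; then H2O), which opens the ring to alcohol 8 with the same E geometry.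

**Further compounds**
F1 | step 2 | 5-[2-(1,3-dioxolan-2-yl)ethyl]-2,3-dihydrofuran | C1(CCC2OCCO2)=CCCO1
F2 | step 8 | (3E,5S)-3-[(4E,8E)-11-hydroxy-4,8-dimethylundeca-4,8-dien-1-ylidene]-5-(2-methylprop-1-en-1-yl)oxolan-2-one | OCC/C=C(\C)CC/C=C(\C)CC/C=C1\C[C@@H](C=C(C)C)OC1=O
F3 | step 10 | furan-3-yllithium | [Li]c1ccoc1
F4 | step 10 | ethyl(furan-3-yl)zinc | CC[Zn]c1ccoc1
F5 | step 10 | (3Z,5S)-3-[(4E,8E,11R)-11-(furan-3-yl)-11-hydroxy-4,8-dimethylundeca-4,8-dien-1-ylidene]-5-(2-methylprop-1-en-1-yl)oxolan-2-one | O[C@H](C/C=C(\C)CC/C=C(\C)CC/C=C1/C[C@@H](C=C(C)C)OC1=O)c1ccoc1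
F6 | step 10 | (1R,3E,7E)-1-(furan-3-yl)-4,8-dimethyl-11-[(3Z,5S)-5-(2-methylprop-1-en-1-yl)-2-oxooxolan-3-ylidene]undeca-3,7-dien-1-yl acetate | CC(=O)O[C@H](C/C=C(\C)CC/C=C(\C)CC/C=C1/C[C@@H](C=C(C)C)OC1=O)c1ccoc1
F7 | step 10 | (1R,3E,7E)-1-(2-hydroxy-5-oxo-2,5-dihydrofuran-3-yl)-4,8-dimethyl-11-[(3Z,5S)-5-(2-methylprop-1-en-1-yl)-2-oxooxolan-3-ylidene]undeca-3,7-dien-1-yl acetate (hemiacetal epimers) | CC(=O)O[C@H](C/C=C(\C)CC/C=C(\C)CC/C=C1/C[C@@H](C=C(C)C)OC1=O)C1=CC(=O)OC1O
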